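**Retrosynthetic overview** (eudesmane numbering; β is the face of the C10 methyl C14)
1. Feature: in ring A the C3 oxygen and the C4 carbinol carbon with its methyl C15 form a masked acyloin that can sit as a C3=C4 enol silane next to C5, and quaternary C10 carries C14 and the one-carbon arm C9. Ring A is therefore the [4+2] adduct of methacrolein (C1, C10, C9, C14) and a 2-silyloxy-3-methyldiene (C2–C6, C15), with bonds C1–C2 and C5–C10.
2. Last bond: the C3–O ester, from triol 24 and (2S,3R)-2,3-dimethyloxirane-2-carboxylic acid 28 (tiglic acid, Sharpless epoxidation).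
3. C7–C11 from a C7 vinyllithium and acetone; ring B (C6=C7) by aldol condensation of keto aldehyde 16 (C8 methyl ketone onto the C6 aldehyde).
4. C8 and C7 from ethylidenation of the C9 aldehyde and hydroboration; C4–OH by Rubottom oxidation of the enol silane, C3–OH by hydride.
5. Ring order: ring A (step 3), then ring B (step 11); the oxirane arrives ready-made in 28.

Key step: step 3

Assumption: the (S)-diphenylprolinol-derived oxazaborolidinium ion is taken to cover the si face at C10 of bound methacrolein, so that the diene adds to the re face; if the sense is the reverse, the enantiomeric catalyst is used and nothing else changes.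

**Route**

Step 1
Reactants: 1 benzyloxyacetaldehyde; 2 3-(triphenylphosphoranylidene)butan-2-one
Product: 3 (E)-5-(benzyloxy)-3-methylpent-3-en-2-one
Conditions: toluene, 90 °C
Reagents that add atoms: none
Why: Wittig olefination with an α-methyl-substituted stabilised acyl ylide, which should give the (E)-trisubstituted enone; no stereocentre is formed.

Step 2
Reactants: 3 (E)-5-(benzyloxy)-3-methylpent-3-en-2-one
Product: 5 (E)-5-(benzyloxy)-3-methyl-2-(triisopropylsilyloxy)penta-1,3-diene, via lithium dienolate 4 (not isolated)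
Conditions: LiN(iPr)2, THF, −78 °C; then iPr3SiOTf, −78 to 0 °C
Reagents that add atoms: triisopropylsilyl triflate CC(C)[Si](OS(=O)(=O)C(F)(F)F)(C(C)C)C(C)C; lithium diisopropylamide [Li]N(C(C)C)C(C)C (lithium stays only in 4)
Why: Kinetic enol silane formation, in which the hindered amide removes a proton from the α′ methyl group to give the cross-conjugated dienolate and the silyl triflate traps it on oxygen, leaving the (E)-C4=C5 bond untouched.

Step 3
Reactants: 5 (E)-5-(benzyloxy)-3-methyl-2-(triisopropylsilyloxy)penta-1,3-diene; 6 methacrolein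
Product: 7 ring A aldehyde (1S,2S)-2-[(benzyloxy)methyl]-1,3-dimethyl-4-[(triisopropylsilyl)oxy]cyclohex-3-ene-1-carbaldehyde
Conditions: (S)-1-(2-methylphenyl)-3,3-diphenyltetrahydro-1H,3H-pyrrolo[1,2-c][1,3,2]oxazaborole C24H24BNO (20 mol %), (CF3SO2)2NH (18 mol %), 6 (1.5 equiv), CH2Cl2, −78 °C
Reagents that add atoms: none
Why: The oxazaborolidinium ion binds the formyl oxygen of 6 (with a formyl C–H···O contact to the ring oxygen) and the s-cis diene adds in a concerted, asynchronous [4+2] cycloaddition in which the nucleophilic CH2 terminus C2 of the silyl dienol ether bonds to the β-carbon C1 ahead of the C5–C10 bond; the closest known reaction type is the cationic-oxazaborolidine-catalysed Diels–Alder reaction of α-substituted acroleins with 2-triisopropylsilyloxy-1,3-dienes. Ring A is closed in this one six-membered [4+2] event, suprafacial on both partners, and C3=C4 is left as the enol silane. C10 is set by the catalyst, whose aryl group covers one face of the bound s-trans enal so that the diene reaches the re face at C10, and C5 follows from the (E)-geometry of C4=C5 together with the exo position of the formyl group, which puts C9 trans to C6 and C14 cis to C6. Regiochemistry is fixed twice, by the 2-silyloxy group (para rule) and by the C5 substituent (ortho rule). The selectivity that has to be secured is exo over endo: the OTIPS group on C3 and the methyl on C4 occupy the space that the catalyst-bound formyl group would need in the endo transition state, a clash of the kind that turns bulky 2-silyloxydienes exo towards Lewis-acid-bound carbonyl dienophiles, and the α-methyl group of 6 itself prefers the endo position.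

Step 4
Reactants: 7 ring A aldehyde
Product: 8 (Z)-propenyl enol silane (7 with CHO replaced by (Z)-CH=CH–CH3; C9=C8–C7)
Conditions: EtPPh3Br, KN(SiMe3)2, THF, 0 °C; then 7, −78 °C to rt
Reagents that add atoms: ethyltriphenylphosphonium bromide CC[P+](c1ccccc1)(c1ccccc1)c1ccccc1.[Br-]
Why: Wittig olefination of the non-enolisable neopentyl aldehyde with the unstabilised ethylidene ylide should give mainly the (Z)-alkene and leave the hindered enol silane intact; the alkene geometry has no consequence later.

Step 5
Reactants: 8 (Z)-propenyl enol silane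
Product: 10 hydroxy ketone (C3 ketone; C4 α-OH and β-CH3; C5 β-CH2OBn; C10 β-CH3 and α-(Z)-propenyl), via silyloxy epoxide 9 (not isolated)
Conditions: mCPBA (1.05 equiv), NaHCO3, CH2Cl2, −40 to −20 °C; then Bu4NF, AcOH, THF, 0 °C
Reagents that add atoms: mCPBA OOC(=O)c1cccc(Cl)c1
Why: Rubottom oxidation, in which the electron-rich tetrasubstituted enol silane is epoxidised much faster than the hindered disubstituted alkene and from the α face, opposite the C5 CH2OBn arm and the C10 methyl, and fluoride opens the silyloxy epoxide to the C3 ketone with the C4 hydroxyl α and C15 β.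

Step 6
Reactants: 10 hydroxy ketone
Product: 11 diol (3β-OH; 4α-OH)
Conditions: NaBH4, MeOH/CH2Cl2, −40 °C
Reagents that add atoms: none
Why: Borohydride reduction of the α-hydroxy ketone, with hydride reaching C3 from the α face, away from the β substituents on C4, C5 and C10 and on the side of the C4 hydroxyl, so that the 3β alcohol, trans to the C4 hydroxyl, should result.

Step 7
Reactants: 11 diol
Product: 12 bis(triethylsilyl) ether
Conditions: Et3SiOTf (3 equiv), 2,6-lutidine, CH2Cl2, −78 to 0 °C
Reagents that add atoms: triethylsilyl triflate CC[Si](CC)(CC)OS(=O)(=O)C(F)(F)F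
Why: Silylation with a silyl triflate, which is reactive enough to cap the tertiary C4 hydroxyl as well as the secondary C3 hydroxyl, so that no free alcohol is left for the oxidation, aldol and organolithium steps.

Step 8
Reactants: 12 bis(triethylsilyl) ether
Product: 14 C8 alcohol (C10–CH2–CH(OH)–CH3; mixture of C8 epimers), via alkylborane 13 (not isolated)
Conditions: 9-BBN, THF, 65 °C; then NaOH, H2O2, 0 °C to rt
Reagents that add atoms: 9-borabicyclo[3.3.1]nonane B1C2CCCC1CCC2 (boron stays only in 13); hydrogen peroxide OO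
Why: Hydroboration–oxidation, in which 9-BBN places boron on C8, the alkene carbon remote from quaternary C10, and oxidation with retention gives the C8 alcohol as an epimer mixture that the later oxidation levels.

Step 9
Reactants: 14 C8 alcohol
Product: 15 C6,C8-diol
Conditions: H2 (1 atm), Pd/C, EtOAc, rt
Reagents that add atoms: none
Why: Hydrogenolysis of the benzyl ether over palladium in a non-protic solvent, which frees the C6 hydroxyl and leaves the silyl ethers alone.

Step 10
Reactants: 15 C6,C8-diol
Product: 16 keto aldehyde (C6 aldehyde; C8 methyl ketone)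
Conditions: (COCl)2, DMSO, CH2Cl2, −78 °C; then Et3N, −78 to 0 °C
Reagents that add atoms: none
Why: Swern oxidation activates both hydroxyls at −78 °C before base is added, so no hydroxy carbonyl intermediate can close to a lactol and be over-oxidised to a lactone, and the C6 aldehyde and C8 ketone form together without loss of configuration at C5.

Step 11
Reactants: 16 keto aldehyde
Product: 18 trans-fused enone (ring B: C6=C7–C8=O), via aldol 17 (not isolated)
Conditions: pyrrolidine (0.5 equiv), AcOH (0.5 equiv), toluene, 50 °C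
Reagents that add atoms: none
Why: Intramolecular aldol condensation (6-enolendo-exo-trig) in which the enamine of the methyl ketone attacks the C6 aldehyde through C7 (attack through C9 would give a four-membered ring) and dehydration gives the C6=C7 enone; the trans ring fusion comes from the equatorial C6 and C9 arms fixed in step 3, and the equatorial C4 silyl ether is poorly aligned for β-elimination.

Step 12
Reactants: 18 trans-fused enone
Product: 19 7-iodo enone
Conditions: I2 (2 equiv), pyridine/CH2Cl2 (1:1), rt
Reagents that add atoms: iodine II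
Why: α-Iodination of the enone by conjugate addition of pyridine, iodination of the enolate and elimination, which marks C7 for the bond to C11.

Step 13
Reactants: 19 7-iodo enone
Product: 20 iodo allylic alcohol (C8–OH; mixture of C8 epimers)
Conditions: NaBH4, CeCl3·7H2O, MeOH, −78 to −40 °C
Reagents that add atoms: none
Why: Luche reduction delivers hydride 1,2 to the enone carbonyl and so removes the electrophile that an organolithium would attack; the C8 configuration does not matter because C8 is re-oxidised in step 15.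

Step 14
Reactants: 20 iodo allylic alcohol
Product: 22 diol (C8–OH; C7–C(CH3)2OH), via dilithio species 21 (not isolated)
Conditions: MeLi (1.1 equiv), then t-BuLi (2.2 equiv), THF/Et2O, −78 °C; acetone (5 equiv), −78 °C; then H2O
Reagents that add atoms: acetone CC(C)=O; methyllithium [Li]C and tert-butyllithium [Li]C(C)(C)C (lithium stays only in 21)
Why: Iodine–lithium exchange on the pre-formed lithium alkoxide gives the C7 vinyllithium, which adds to acetone to form the C7–C11 bond and the tertiary C11 carbinol.

Step 15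
Reactants: 22 diol
Product: 23 hydroxy enone bis(triethylsilyl) ether
Conditions: Dess–Martin periodinane, NaHCO3, CH2Cl2, 0 °C
Reagents that add atoms: none
Why: Dess–Martin oxidation of the only secondary alcohol restores the C8 ketone in conjugation with C6=C7, the tertiary C11 alcohol and the silyl ethers being inert.

Step 16
Reactants: 23 hydroxy enone bis(triethylsilyl) ether
Product: 24 triol enone (3β-OH; 4α-OH; 11-OH)
Conditions: HF·pyridine, pyridine, THF, 0 °C to rt
Reagents that add atoms: none
Why: Fluoride cleavage of both triethylsilyl ethers under buffered conditions that should leave the enone and the tertiary allylic alcohol unchanged.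

Step 17
Reactants: 25 tiglic acid
Product: 26 (E)-2-methylbut-2-en-1-ol
Conditions: LiAlH4, Et2O, 0 °C to rt
Reagents that add atoms: none
Why: Hydride reduction of the carboxylic acid to the primary allylic alcohol, with the trisubstituted alkene and its (E)-geometry retained.

Step 18
Reactants: 26 (E)-2-methylbut-2-en-1-ol
Product: 27 ((2R,3R)-2,3-dimethyloxiran-2-yl)methanol
Conditions: Ti(OiPr)4 (10 mol %), D-(−)-diisopropyl tartrate (12 mol %), t-BuOOH, 4 Å molecular sieves, CH2Cl2, −20 °C
Reagents that add atoms: tert-butyl hydroperoxide CC(C)(C)OO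
Why: Sharpless asymmetric epoxidation, in which the titanium complex of the D-(−)-tartrate delivers oxygen to the face of the (E)-allylic alcohol that gives the (2R,3R)-epoxide, the cis relation of the two methyl groups coming from the (E)-alkene.

Step 19
Reactants: 27 ((2R,3R)-2,3-dimethyloxiran-2-yl)methanol
Product: 28 (2S,3R)-2,3-dimethyloxirane-2-carboxylic acid
Conditions: TEMPO (20 mol %), PhI(OAc)2 (2.2 equiv), MeCN/H2O (1:1), rt
Reagents that add atoms: water O
Why: Oxoammonium-mediated oxidation of the primary alcohol through the aldehyde hydrate to the acid, which does not touch the oxirane or its stereocentres (the C2 descriptor changes from R to S only through the CIP priorities).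

Step 20
Reactants: 24 triol enone; 28 (2S,3R)-2,3-dimethyloxirane-2-carboxylic acid
Product: 30 target CNP0272928.2, via mixed anhydride 29 (not isolated)
Conditions: 28, 2,4,6-trichlorobenzoyl chloride, Et3N, toluene, rt; then 24, DMAP, toluene, rt to 40 °C
Reagents that add atoms: 2,4,6-trichlorobenzoyl chloride O=C(Cl)c1c(Cl)cc(Cl)cc1Cl (its atoms stay only in 29)
Why: Yamaguchi esterification, in which DMAP attacks the aliphatic carbonyl of the mixed anhydride and the acylpyridinium acylates the only secondary hydroxyl (C3), the tertiary C4 and C11 hydroxyls being too hindered, with no change at any stereocentre.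

**Compound list**
1 | benzyloxyacetaldehyde | O=CCOCc1ccccc1 | starting material
2 | 3-(triphenylphosphoranylidene)butan-2-one | CC(=O)C(C)=P(c1ccccc1)(c1ccccc1)c1ccccc1 | starting material
3 | (E)-5-(benzyloxy)-3-methylpent-3-en-2-one | CC(=O)/C(C)=C/COCc1ccccc1 | intermediate
4 | lithium (E)-5-(benzyloxy)-3-methylpenta-1,3-dien-2-olate | [Li]OC(=C)/C(C)=C/COCc1ccccc1 | intermediate (not isolated)
5 | (E)-5-(benzyloxy)-3-methyl-2-(triisopropylsilyloxy)penta-1,3-diene | C=C(O[Si](C(C)C)(C(C)C)C(C)C)/C(C)=C/COCc1ccccc1 | intermediate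
6 | methacrolein | C=C(C)C=O | starting material
7 | ring A aldehyde, (1S,2S)-2-[(benzyloxy)methyl]-1,3-dimethyl-4-[(triisopropylsilyl)oxy]cyclohex-3-ene-1-carbaldehyde (CHO trans to CH2OBn) | O=C[C@@]1(C)CCC(O[Si](C(C)C)(C(C)C)C(C)C)=C(C)[C@@H]1COCc1ccccc1 | intermediate
8 | (Z)-propenyl enol silane (C10: β-CH3, α-(Z)-prop-1-enyl; C5: β-CH2OBn) | C/C=C\[C@@]1(C)CCC(O[Si](C(C)C)(C(C)C)C(C)C)=C(C)[C@@H]1COCc1ccccc1 | intermediate
9 | 3α,4α-epoxide of 8 (3β-OTIPS, 4β-CH3) | CC(C)[Si](C(C)C)(C(C)C)O[C@@]12CC[C@](C)(/C=C\C)[C@@H](COCc3ccccc3)[C@]1(C)O2 | intermediate (not isolated)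
10 | hydroxy ketone (C3 ketone; 4α-OH, 4β-CH3; 5β-CH2OBn; 10β-CH3, 10α-(Z)-propenyl) | O=C1CC[C@](C)(/C=C\C)[C@@H](COCc2ccccc2)[C@]1(C)O | intermediate
11 | 3β,4α-diol | O[C@H]1CC[C@](C)(/C=C\C)[C@@H](COCc2ccccc2)[C@]1(C)O | intermediate
12 | 3β,4α-bis(triethylsilyl) ether | CC[Si](CC)(CC)O[C@H]1CC[C@](C)(/C=C\C)[C@@H](COCc2ccccc2)[C@]1(C)O[Si](CC)(CC)CC | intermediate
13 | B-alkyl-9-BBN (boron on C8; C8 epimers) | CC[Si](CC)(CC)O[C@H]1CC[C@](C)(CC(C)B2C3CCCC2CCC3)[C@@H](COCc2ccccc2)[C@]1(C)O[Si](CC)(CC)CC | intermediate (not isolated)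
14 | C8 alcohol (10α-CH2CH(OH)CH3; C8 epimers) | CC[Si](CC)(CC)O[C@H]1CC[C@](C)(CC(C)O)[C@@H](COCc2ccccc2)[C@]1(C)O[Si](CC)(CC)CC | intermediate
15 | C6,C8-diol (5β-CH2OH; C8 epimers) | CC[Si](CC)(CC)O[C@H]1CC[C@](C)(CC(C)O)[C@@H](CO)[C@]1(C)O[Si](CC)(CC)CC | intermediate
16 | keto aldehyde (5β-CHO; 10α-CH2C(O)CH3) | CC[Si](CC)(CC)O[C@H]1CC[C@](C)(CC(C)=O)[C@@H](C=O)[C@]1(C)O[Si](CC)(CC)CC | intermediate
17 | aldol (6-hydroxy-8-oxo trans-decalin; C6 epimers) | CC[Si](CC)(CC)O[C@H]1CC[C@]2(C)CC(=O)CC(O)[C@H]2[C@]1(C)O[Si](CC)(CC)CC | intermediate (not isolated)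
18 | trans-fused enone (6-en-8-one; 3β,4α-bis-OTES; 5α-H; 10β-CH3) | CC[Si](CC)(CC)O[C@H]1CC[C@]2(C)CC(=O)C=C[C@H]2[C@]1(C)O[Si](CC)(CC)CC | intermediate
19 | 7-iodo enone | CC[Si](CC)(CC)O[C@H]1CC[C@]2(C)CC(=O)C(I)=C[C@H]2[C@]1(C)O[Si](CC)(CC)CC | intermediate
20 | 7-iodo-6-en-8-ol (C8 epimers) | CC[Si](CC)(CC)O[C@H]1CC[C@]2(C)CC(O)C(I)=C[C@H]2[C@]1(C)O[Si](CC)(CC)CC | intermediate
21 | C7-lithio lithium C8-alkoxide (C8 epimers) | CC[Si](CC)(CC)O[C@H]1CC[C@]2(C)CC(O[Li])C([Li])=C[C@H]2[C@]1(C)O[Si](CC)(CC)CC | intermediate (not isolated)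
22 | 8,11-diol (7-(2-hydroxypropan-2-yl)-6-en-8-ol; C8 epimers) | CC[Si](CC)(CC)O[C@H]1CC[C@]2(C)CC(O)C(C(C)(C)O)=C[C@H]2[C@]1(C)O[Si](CC)(CC)CC | intermediate
23 | 11-hydroxy-6-en-8-one, 3β,4α-bis(triethylsilyl) ether | CC[Si](CC)(CC)O[C@H]1CC[C@]2(C)CC(=O)C(C(C)(C)O)=C[C@H]2[C@]1(C)O[Si](CC)(CC)CC | intermediate
24 | 3β,4α,11-trihydroxyeudesm-6-en-8-one | O[C@H]1CC[C@]2(C)CC(=O)C(C(C)(C)O)=C[C@H]2[C@]1(C)O | intermediate
25 | tiglic acid | C/C=C(\C)C(=O)O | starting material
26 | (E)-2-methylbut-2-en-1-ol | C/C=C(\C)CO | intermediate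
27 | ((2R,3R)-2,3-dimethyloxiran-2-yl)methanol | C[C@H]1O[C@]1(C)CO | intermediate
28 | (2S,3R)-2,3-dimethyloxirane-2-carboxylic acid | C[C@H]1O[C@]1(C)C(=O)O | intermediate
29 | mixed anhydride of 28 with 2,4,6-trichlorobenzoic acid | C[C@H]1O[C@]1(C)C(=O)OC(=O)c1c(Cl)cc(Cl)cc1Cl | intermediate (not isolated)
30 | CNP0272928.2: (3S,4S,5R,10R)-4,11-dihydroxy-8-oxoeudesm-6-en-3-yl (2S,3R)-2,3-dimethyloxirane-2-carboxylate | C[C@H]1O[C@]1(C)C(=O)O[C@H]1CC[C@]2(C)CC(=O)C(C(C)(C)O)=C[C@H]2[C@]1(C)O | target

**Step count**
Total: 20 steps. Longest linear sequence: 17 steps (steps 1–16 and 20); the acid branch (steps 17–19) joins at step 20.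

**Three steps most likely to fail**

Step 3 (Diels–Alder). What may go wrong: the exo preference is too small, so the formyl group goes endo and C9 ends cis to C6. Fallback, from diene 5, returning at keto aldehyde 16: the two substituents on C10 exchange roles, so that the endo mode becomes the useful one. Diene 5 is combined with 2-methylenepent-4-enal F1 (from pent-4-enal by amine-catalysed α-methylenation with formaldehyde) under the enantiomeric (R)-oxazaborolidinium catalyst. The endo adduct F2 then carries the formyl group cis to the C6 arm and the allyl group trans to it. The formyl group is taken down to the C14 methyl through tosylhydrazone F3 (TsNHNH2) and its reduction with catecholborane and NaOAc, giving the 10β-methyl-10α-allyl enol silane F4. Rubottom oxidation (mCPBA, then Bu4NF/AcOH) through silyloxy epoxide F5 gives hydroxy ketone F6, NaBH4 gives diol F7 and Et3SiOTf gives bis(triethylsilyl) ether F8, as in steps 5 to 7. Wacker oxidation of the allyl group (PdCl2, CuCl, O2, DMF/H2O) gives methyl ketone F9, hydrogenolysis gives primary alcohol F10, and Swern oxidation gives 16.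

Step 11 (aldol condensation). What may go wrong: the aldehyde forms an enamine at C5, which leads to epimerisation at C5 or β-elimination of the C4 silyloxy group before ring B closes. Fallback, from keto aldehyde 16, returning at enone 18: bond formation and dehydration are separated. Kinetic deprotonation of the methyl ketone with LiN(SiMe3)2 in THF at −78 °C gives the C7 lithium enolate, which closes onto the C6 aldehyde to give aldol 17, now isolated. Mesylation (MsCl, Et3N) gives mesylate F11, and DBU eliminates it to 18.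

Step 14 (vinyllithium and acetone). What may go wrong: proton transfer from acetone to the hindered vinyllithium (giving the de-iodinated alkene) or incomplete exchange next to the alkoxide. Fallback, from iodo allylic alcohol 20, returning at diol 22: C11 is brought in by palladium catalysis. Methoxycarbonylation of the vinyl iodide (PdCl2(PPh3)2, CO, MeOH, Et3N, DMF) gives the unsaturated methyl ester F12, and excess MeMgBr in THF converts the ester into the tertiary alcohol 22.

**Further compounds**
F1 | step 3 | 2-methylenepent-4-enal | C=CCC(=C)C=O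
F2 | step 3 | endo adduct (C10: β-CHO, α-allyl; C5: β-CH2OBn; C3=C4 enol silane) | O=C[C@]1(CC=C)CCC(O[Si](C(C)C)(C(C)C)C(C)C)=C(C)[C@@H]1COCc1ccccc1
F3 | step 3 | tosylhydrazone of F2 | Cc1ccc(cc1)S(=O)(=O)N/N=C/[C@]1(CC=C)CCC(O[Si](C(C)C)(C(C)C)C(C)C)=C(C)[C@@H]1COCc1ccccc1
F4 | step 3 | 10β-methyl-10α-allyl enol silane | C[C@]1(CC=C)CCC(O[Si](C(C)C)(C(C)C)C(C)C)=C(C)[C@@H]1COCc1ccccc1
F5 | step 3 | 3α,4α-epoxide of F4 | CC(C)[Si](C(C)C)(C(C)C)O[C@@]12CC[C@](C)(CC=C)[C@@H](COCc3ccccc3)[C@]1(C)O2
F6 | step 3 | hydroxy ketone (C3 ketone; 4α-OH; 10α-allyl) | O=C1CC[C@](C)(CC=C)[C@@H](COCc2ccccc2)[C@]1(C)O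
F7 | step 3 | 3β,4α-diol (10α-allyl) | O[C@H]1CC[C@](C)(CC=C)[C@@H](COCc2ccccc2)[C@]1(C)O
F8 | step 3 | 3β,4α-bis(triethylsilyl) ether (10α-allyl) | CC[Si](CC)(CC)O[C@H]1CC[C@](C)(CC=C)[C@@H](COCc2ccccc2)[C@]1(C)O[Si](CC)(CC)CC
F9 | step 3 | methyl ketone (10α-CH2C(O)CH3; 5β-CH2OBn) | CC[Si](CC)(CC)O[C@H]1CC[C@](C)(CC(C)=O)[C@@H](COCc2ccccc2)[C@]1(C)O[Si](CC)(CC)CC
F10 | step 3 | hydroxy ketone (10α-CH2C(O)CH3; 5β-CH2OH) | CC[Si](CC)(CC)O[C@H]1CC[C@](C)(CC(C)=O)[C@@H](CO)[C@]1(C)O[Si](CC)(CC)CC
F11 | step 11 | C6 mesylate of aldol 17 | CC[Si](CC)(CC)O[C@H]1CC[C@]2(C)CC(=O)CC(OS(C)(=O)=O)[C@H]2[C@]1(C)O[Si](CC)(CC)CC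
F12 | step 14 | methyl 8-hydroxy-6-ene-7-carboxylate (C8 epimers) | CC[Si](CC)(CC)O[C@H]1CC[C@]2(C)CC(O)C(C(=O)OC)=C[C@H]2[C@]1(C)O[Si](CC)(CC)CC
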